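## Retrosynthetic overview
1. The cage THF ring (C1–O–C10) is closed last, by acid-mediated transacetalization of the 1-OMe acetal onto the C10 alcohol.
2. The (E)-arylidene γ-lactone comes from Pd/CO cyclocarbonylation of a homopropargylic alcohol (C8–OH, C10–C≡C–Ar). The alkyne comes from chelation-controlled ethynyl addition to an α-hydroxy aldehyde, then Sonogashira coupling.
3. Key step: the C8–O bond and the C6=C7 alkene form together by a Mislow–Evans [2,3]-sigmatropic shift of a C6 allylic selenoxide on the convex β-face.
4. The C6 selenide comes from the TBS dienol ether of an enal by γ-selenenylation. The enal comes from genipin, which already supplies the dihydropyran, the cyclopentene and the C5/C9 centres.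
5. Ring order: pyran and cyclopentene are pre-formed, then the spiro-lactone (step 8), then the cage THF (step 9).

Assumptions:
- Genipin is the commercial natural (4aS,7aS) compound. Its anomeric C1 centre is carried as a mixture, which converges in the last step.
- Chelation-controlled addition in step 6 gives the desired C10 epimer as the major product.

## Route

**Step 1**
Reactants: 1 genipin; 2 methanol
Product: 3 1-O-methylgenipin (methyl acetal, anomeric mixture)
Conditions: PPTS (10 mol %), MeOH, 40 °C
Reagents that add atoms: methanol, CO
Why: Acid-catalysed acetalisation masks the labile hemiacetal so that later oxidations and organometallic steps are clean, and the anomeric mixture is harmless because C1 is re-set in the last step.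

**Step 2**
Reactants: 3
Product: 4 enal (10-oxo-1-O-methylgenipin)
Conditions: MnO2 (20 equiv), CH2Cl2, 25 °C
Reagents that add atoms: none
Why: MnO2 oxidation is selective for the allylic primary alcohol and leaves the acetal and the enol-ether ester untouched.

**Step 3**
Reactants: 4; 5 tert-butyldimethylsilyl triflate
Product: 6 TBS dienol ether of 4 (1-silyloxy-diene, C10=C8–C7=C6)
Conditions: TBSOTf (1.3 equiv), Et3N (3 equiv), CH2Cl2, –78 → 0 °C; non-aqueous work-up (hexane trituration, filtration)
Reagents that add atoms: TBSOTf, CC(C)(C)[Si](C)(C)OS(=O)(=O)C(F)(F)F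
Why: Soft silyl-triflate/amine enolisation of the enal removes a γ-H at C6 (the only γ-H; C8 has no α-H) to give the silyl dienol ether. Isolating it without acid keeps the 1-OMe acetal intact before the selenenylation.

**Step 4**
Reactants: 6; 7 phenylselenenyl chloride
Product: 8 γ-selenide enal (1-O-methyl-6β-phenylselanyl-10-oxo compound; C7=C8 enal retained)
Conditions: PhSeCl (1.1 equiv), CH2Cl2, –78 → 0 °C
Reagents that add atoms: phenylselenenyl chloride, Cl[Se]c1ccccc1
Why: Vinylogous electrophilic selenenylation of the dienol ether occurs at the unhindered γ-carbon C6 (α-attack at C8 would build a crowded quaternary centre), and TBSCl is lost to regenerate the enal. PhSe⁺ approaches from the convex β-face (the H5/H9 face), because the cis-fused pyran ring shields the α-face.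

**Step 5** (key step)
Reactants: 8; 9 hydrogen peroxide
Product: 10 α-hydroxy aldehyde (1-OMe; C8 quaternary bearing OH and CHO; C6=C7 cyclopentene)
Conditions: 30 % aq. H2O2 (5 equiv), pyridine, CH2Cl2, 0 → 25 °C
Reagents that add atoms: hydrogen peroxide, OO
Why: H2O2 oxidises the selenide to the allylic selenoxide, which undergoes the Mislow–Evans [2,3]-sigmatropic shift. The shift is suprafacial, so O is delivered to C8 on the same β-face as Se, and the alkene moves to C6=C7. The selenenate is hydrolysed by the aqueous medium, giving the tertiary alcohol with the configuration the target needs (C8–O cis to H9, C8–C10 cis to C1).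

**Step 6**
Reactants: 10; 11 ethynylmagnesium bromide
Product: 12 propargylic diol
Conditions: HC≡CMgBr (3 equiv), THF, –78 → –30 °C; aq. NH4Cl
Reagents that add atoms: ethynylmagnesium bromide, C#C[Mg]Br
Why: This is a Cram-chelate addition to the five-membered Mg chelate of the C8 alkoxide and the aldehyde. The nucleophile attacks the carbonyl face on the side of the smaller sp2 C7 and away from C9, which sets C10 with the oxygen cis to C1, as the cage requires.

**Step 7**
Reactants: 12; 13 4-iodophenyl acetate
Product: 14 aryl alkyne diol
Conditions: Pd(PPh3)2Cl2 (5 mol %), CuI (10 mol %), Et3N, THF, 25 °C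
Reagents that add atoms: 4-iodophenyl acetate, CC(=O)Oc1ccc(I)cc1
Why: Sonogashira coupling is chemoselective for the terminal alkyne. A tertiary amine base is used because primary or secondary amines would add to C3 of the enol-ether ester, and the aryl acetate survives these mild conditions.

**Step 8**
Reactants: 14; 15 carbon monoxide
Product: 16 (E)-arylidene spirolactone, 1-OMe
Conditions: Pd(OAc)2 (10 mol %), PPh3 (40 mol %), p-TsOH·H2O (20 mol %), CO (10 atm), THF, 80 °C
Reagents that add atoms: carbon monoxide, [C-]#[O+]
Why: This is Pd-catalysed intramolecular hydroalkoxycarbonylation (cyclocarbonylation) of a homopropargylic alcohol. Syn-hydropalladation places Pd on the carbon next to C10 and H on the aryl-bearing carbon. CO insertion then puts the acyl group cis to Pd and therefore trans to Ar, and closure by the tertiary O8–H in 5-exo mode gives the E-arylidene γ-lactone. The C10–OH could only give a β-lactone and is untouched.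

**Step 9**
Reactants: 16
Product: 17 3-O-acetylprismatomerin
Conditions: p-TsOH·H2O (10 mol %), 4 Å MS, CH2Cl2, 25–40 °C
Reagents that add atoms: none
Why: Acid ionises the 1-OMe acetal to the oxocarbenium ion (MeOH is lost), and the cis-disposed C10–OH traps it intramolecularly (transacetalization). Only the cis-fused cage is geometrically possible, so C1 is set as in the target, and C10 is unchanged because no bond to it is broken.

## Compound list
1 | genipin, (4aS,7aS), C1 anomeric mixture | COC(=O)C1=CO[CH](O)[C@@H]2C(CO)=CC[C@H]12 | starting material
2 | methanol | CO | starting material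
3 | 1-O-methylgenipin (anomeric mixture) | COC(=O)C1=CO[CH](OC)[C@@H]2C(CO)=CC[C@H]12 | intermediate
4 | 10-oxo-1-O-methylgenipin (enal) | COC(=O)C1=CO[CH](OC)[C@@H]2C(C=O)=CC[C@H]12 | intermediate
5 | tert-butyldimethylsilyl triflate | CC(C)(C)[Si](C)(C)OS(=O)(=O)C(F)(F)F | starting material
6 | TBS dienol ether of 4 | COC(=O)C1=CO[CH](OC)[C@@H]2C(=CO[Si](C)(C)C(C)(C)C)C=C[C@H]12 | intermediate
7 | phenylselenenyl chloride | Cl[Se]c1ccccc1 | starting material
8 | 6β-phenylselanyl enal | COC(=O)C1=CO[CH](OC)[C@@H]2C(C=O)=C[C@@H]([Se]c3ccccc3)[C@H]12 | intermediate
9 | hydrogen peroxide | OO | starting material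
10 | 8β-hydroxy-8-formyl Δ6,7 α-hydroxy aldehyde, 1-OMe | COC(=O)C1=CO[CH](OC)[C@@H]2[C@](O)(C=O)C=C[C@H]12 | intermediate
11 | ethynylmagnesium bromide | C#C[Mg]Br | starting material
12 | propargylic diol | COC(=O)C1=CO[CH](OC)[C@@H]2[C@](O)([C@@H](O)C#C)C=C[C@H]12 | intermediate
13 | 4-iodophenyl acetate | CC(=O)Oc1ccc(I)cc1 | starting material
14 | aryl alkyne diol | COC(=O)C1=CO[CH](OC)[C@@H]2[C@](O)([C@@H](O)C#Cc3ccc(OC(C)=O)cc3)C=C[C@H]12 | intermediate
15 | carbon monoxide | [C-]#[O+] | starting material
16 | (E)-arylidene spirolactone, 1-OMe | COC(=O)C1=CO[CH](OC)[C@@H]2[C@]3(C=C[C@H]12)OC(=O)/C(=C/c4ccc(OC(C)=O)cc4)[C@@H]3O | intermediate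
17 | 3-O-acetylprismatomerin | COC(=O)C1=CO[C@@H]2O[C@H]3/C(=C\c4ccc(OC(C)=O)cc4)C(=O)O[C@]34C=C[C@H]1[C@H]24 | target

## Totals
- Total steps: 9
- Longest linear sequence: 9

## Three steps most likely to fail
1. **Step 4 (γ-selenenylation), with the step 5 selenoxide shift.** Attack at C8 instead of C6, or syn-selenoxide elimination toward the cis C5–H in step 5 instead of the [2,3] shift, would spoil the sequence. Fallback: treat dienol ether 6 directly with DMDO (Rubottom hydroxylation with 1,4-silyl shift) to give the 8-OTBS aldehyde from the convex face, then remove the silyl group with HF·pyridine to reach 10 without any sigmatropic shift.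
2. **Step 6 (C10 diastereoselectivity).** The wrong epimer cannot form the cage. Fallback: oxidise the propargylic alcohol to the ynone (DMP) and reduce it with chelating Zn(BH4)2. If the wrong epimer still dominates, invert C10 by Mitsunobu reaction with p-nitrobenzoic acid followed by mild methanolysis.
3. **Step 8 (Pd/CO cyclocarbonylation).** The hindered tertiary alcohol, or acid-induced ionisation of the acetal at 80 °C, may cause failure. Fallback: skip the Sonogashira step, cyclocarbonylate the terminal-alkyne diol 12 to the α-methylene lactone, close the cage as in step 9, then introduce the aryl group by Heck coupling with 13.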